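**Retrosynthetic overview**
1. Target 21 ⇒ 2′-hydroxychalcone triacetate 8 + acetylated aryl-diene-yne 18. One final operation does an asymmetric exo Diels–Alder (cyclohexene, all three stereocentres) and then, in the same flask, global deacetylation with 5-endo-dig closure of the furan ring.
2. 8 ⇒ morachalcone A 7 ⇒ Claisen–Schmidt of 3-prenylresacetophenone 3 with bis-MOM aldehyde 5.
3. 18 ⇒ 4-bromo-6-iodoresorcinol diacetate 11: Sonogashira at C–I with alkyne 14, then Suzuki at C–Br with dienylboronate 17.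
4. Ring order: cyclohexene, then furan, both in the last operation; all benzene rings are bought.

Assumption: the (S)-VANOL borate is taken to shield the Cα-Re face of the boron-chelated chalcone (spiro-borate model, not a confirmed precedent); if the first run gives the antipode, (R)-VANOL is used with nothing else changed.

**Route**

Step 1
Reactants: 1 2,4-dihydroxyacetophenone; 2 prenyl bromide
Product: 3 1-[2,4-dihydroxy-3-(3-methylbut-2-en-1-yl)phenyl]ethan-1-one
Conditions: KOH (10% aq), 0 °C → rt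
Reagents that add atoms: none
Why: Phenoxide C-alkylation (direct C-prenylation) of the dianion in water goes mainly to C3, the carbon between the two oxygens; the 5-prenyl and O-prenyl isomers are removed on silica.

Step 2
Reactants: 4 2,4-dihydroxybenzaldehyde
Product: 5 2,4-bis(methoxymethoxy)benzaldehyde
Conditions: MOMCl, NaH, DMF, 0 °C → rt
Reagents that add atoms: chloromethyl methyl ether (MOMCl), COCCl
Why: Williamson-type O-alkylation (MOM protection) removes the phenoxide donation that would make the aldehyde unreactive in the aldol step.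

Step 3
Reactants: 3; 5
Product: 6 (E)-3-[2,4-bis(methoxymethoxy)phenyl]-1-[2,4-dihydroxy-3-(3-methylbut-2-en-1-yl)phenyl]prop-2-en-1-one
Conditions: LiHMDS (3.5 equiv), THF, −78 °C → rt; 1 M HCl
Reagents that add atoms: none
Why: Claisen–Schmidt aldol condensation through the lithium trianion (two phenoxides plus enolate) of the unprotected ketone, with E1cB loss of water giving the E-enone.

Step 4
Reactants: 6
Product: 7 morachalcone A, (E)-1-[2,4-dihydroxy-3-(3-methylbut-2-en-1-yl)phenyl]-3-(2,4-dihydroxyphenyl)prop-2-en-1-one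
Conditions: 3 M HCl, MeOH, 50 °C
Reagents that add atoms: none
Why: Acid-catalysed acetal methanolysis removes both MOM groups; the prenyl group and the enone tolerate brief, mild HCl/MeOH.

Step 5
Reactants: 7
Product: 8 4-[(E)-3-[4-acetoxy-2-hydroxy-3-(3-methylbut-2-en-1-yl)phenyl]-3-oxoprop-1-en-1-yl]-1,3-phenylene diacetate (morachalcone A 4′,2,4-triacetate, 2′-OH free)
Conditions: Ac2O (3.2 equiv), Et3N, CH2Cl2, 0 °C
Reagents that add atoms: acetic anhydride, CC(=O)OC(C)=O
Why: Chemoselective O-acetylation: the 2′-OH is hydrogen-bonded to the ketone and reacts last, so it stays free for boron chelation while the three acetates make the enone a better dienophile.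

Step 6
Reactants: 9 4-bromoresorcinol
Product: 10 4-bromo-6-iodobenzene-1,3-diol
Conditions: ICl (1.05 equiv), Et2O, 0 °C → rt
Reagents that add atoms: iodine monochloride, ClI
Why: Electrophilic aromatic iodination goes to C6, which is ortho/para to the two hydroxyls and less hindered than C2.

Step 7
Reactants: 10
Product: 11 4-bromo-6-iodo-1,3-phenylene diacetate
Conditions: Ac2O, Et3N, DMAP (cat.), CH2Cl2, 0 °C → rt
Reagents that add atoms: acetic anhydride, CC(=O)OC(C)=O
Why: Phenol acylation masks both oxygens so that the later o-alkynyl aryl acetate cannot close to the benzofuran before the last operation.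

Step 8
Reactants: 12 3,5-dihydroxybenzaldehyde
Product: 14 5-ethynyl-1,3-phenylene diacetate, via 5-ethynylbenzene-1,3-diol 13 (not isolated)
Conditions: Bestmann–Ohira reagent, K2CO3 (4 equiv), MeOH, rt; evaporate; Ac2O, Et3N, CH2Cl2, 0 °C → rt
Reagents that add atoms: dimethyl (1-diazo-2-oxopropyl)phosphonate (Bestmann–Ohira reagent), CC(=O)C(=[N+]=[N-])P(=O)(OC)OC; acetic anhydride, CC(=O)OC(C)=O
Why: Seyferth–Gilbert homologation (Ohira–Bestmann variant) works on the free aldehyde because meta-phenoxides do not conjugate with it, and the crude diphenol is acetylated in the same flask.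

Step 9
Reactants: 11; 14
Product: 15 4-bromo-6-[(3,5-diacetoxyphenyl)ethynyl]-1,3-phenylene diacetate
Conditions: PdCl2(PPh3)2 (2 mol %), CuI (4 mol %), Et3N, THF, rt
Reagents that add atoms: none
Why: Sonogashira coupling at rt is selective for C–I over C–Br, and the acetylated ortho oxygen cannot undergo the usual heteroannulation.

Step 10
Reactants: 16 2-methylbut-1-en-3-yne
Product: 17 (E)-4,4,5,5-tetramethyl-2-(3-methylbuta-1,3-dien-1-yl)-1,3,2-dioxaborolane
Conditions: HBpin, Cp2Zr(H)Cl (5 mol %), Et3N (10 mol %), neat, 60 °C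
Reagents that add atoms: pinacolborane, CC1(C)OBOC1(C)C
Why: Zirconium-catalysed syn-hydroboration (hydrozirconation/transmetalation) of the terminal alkyne is anti-Markovnikov and gives the E-dienylboronate, leaving the 1,1-disubstituted alkene untouched.

Step 11
Reactants: 15; 17
Product: 18 4-[(3,5-diacetoxyphenyl)ethynyl]-6-[(E)-3-methylbuta-1,3-dien-1-yl]-1,3-phenylene diacetate
Conditions: Pd(OAc)2 (3 mol %), SPhos (6 mol %), CsF (anhydrous), 1,4-dioxane, 65 °C
Reagents that add atoms: none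
Why: Suzuki–Miyaura coupling at the aryl bromide retains the E-alkene geometry, and anhydrous fluoride activation is chosen to spare the four aryl acetates.

Step 12
Reactants: 8; 18
Product: 21 [2,4-dihydroxy-3-(3-methylbut-2-en-1-yl)phenyl][(1R,2R,6S)-6-(2,4-dihydroxyphenyl)-2-[2-(3,5-dihydroxyphenyl)-6-hydroxy-1-benzofuran-5-yl]-4-methylcyclohex-3-en-1-yl]methanone (CNP0150120.1), via alkynyl cycloadduct heptaacetate 19 (not isolated), via alkynyl octaphenol 20 (not isolated)
Conditions: (S)-VANOL, BH3·THF, AcOH (1.5 equiv each), THF, rt, 1 h, evaporate; 8, 18 (1.5 equiv), PhCF3, rt, 48 h; then degassed MeOH, K2CO3 (15 equiv), CuI (10 mol %), Ar, 45 °C, 6 h; 1 M HCl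
Reagents that add atoms: none
Why: Proposed new method: a chiral biaryl-diol borate-promoted Diels–Alder of a 2′-hydroxychalcone (known reaction type) is telescoped with a Zemplén-type methanolysis of all seven acetates and a Cu(I)/base 5-endo-dig hydroalkoxylation of the freed o-alkynylphenoxide (the cyclisation half of a Sonogashira–heteroannulation benzofuran synthesis); the 2′-O/C=O boron chelate activates the enone, the more nucleophilic CH2 terminus of the diene bonds to Cβ, the (S)-VANOL wall is expected to block the Cα-Re face so the diene adds to the Cα-Si/Cβ-Si face, the E-enone fixes the acyl/aryl trans relationship and the exo transition state puts the diene aryl trans to the acyl group, giving the all-trans (1R,2R,6S) ring, which is the thermodynamically preferred triequatorial isomer and is not epimerised by the base phase.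

**Compound list**
1 | 2,4-dihydroxyacetophenone | CC(=O)c1ccc(O)cc1O | starting material
2 | prenyl bromide (1-bromo-3-methylbut-2-ene) | CC(C)=CCBr | starting material
3 | 1-[2,4-dihydroxy-3-(3-methylbut-2-en-1-yl)phenyl]ethan-1-one | CC(=O)c1ccc(O)c(CC=C(C)C)c1O | intermediate
4 | 2,4-dihydroxybenzaldehyde | O=Cc1ccc(O)cc1O | starting material
5 | 2,4-bis(methoxymethoxy)benzaldehyde | COCOc1ccc(C=O)c(OCOC)c1 | intermediate
6 | (E)-3-[2,4-bis(methoxymethoxy)phenyl]-1-[2,4-dihydroxy-3-(3-methylbut-2-en-1-yl)phenyl]prop-2-en-1-one | CC(C)=CCc1c(O)ccc(C(=O)/C=C/c2ccc(OCOC)cc2OCOC)c1O | intermediate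
7 | morachalcone A | CC(C)=CCc1c(O)ccc(C(=O)/C=C/c2ccc(O)cc2O)c1O | intermediate
8 | morachalcone A 4′,2,4-triacetate (2′-OH free) | CC(C)=CCc1c(OC(C)=O)ccc(C(=O)/C=C/c2ccc(OC(C)=O)cc2OC(C)=O)c1O | intermediate
9 | 4-bromoresorcinol | Oc1ccc(Br)c(O)c1 | starting material
10 | 4-bromo-6-iodobenzene-1,3-diol | Oc1cc(O)c(I)cc1Br | intermediate
11 | 4-bromo-6-iodo-1,3-phenylene diacetate | CC(=O)Oc1cc(OC(C)=O)c(I)cc1Br | intermediate
12 | 3,5-dihydroxybenzaldehyde | O=Cc1cc(O)cc(O)c1 | starting material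
13 | 5-ethynylbenzene-1,3-diol (not isolated) | C#Cc1cc(O)cc(O)c1 | intermediate
14 | 5-ethynyl-1,3-phenylene diacetate | C#Cc1cc(OC(C)=O)cc(OC(C)=O)c1 | intermediate
15 | 4-bromo-6-[(3,5-diacetoxyphenyl)ethynyl]-1,3-phenylene diacetate | CC(=O)Oc1cc(OC(C)=O)c(C#Cc2cc(OC(C)=O)cc(OC(C)=O)c2)cc1Br | intermediate
16 | 2-methylbut-1-en-3-yne | C=C(C)C#C | starting material
17 | (E)-4,4,5,5-tetramethyl-2-(3-methylbuta-1,3-dien-1-yl)-1,3,2-dioxaborolane | C=C(C)/C=C/B1OC(C)(C)C(C)(C)O1 | intermediate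
18 | 4-[(3,5-diacetoxyphenyl)ethynyl]-6-[(E)-3-methylbuta-1,3-dien-1-yl]-1,3-phenylene diacetate | C=C(C)/C=C/c1cc(C#Cc2cc(OC(C)=O)cc(OC(C)=O)c2)c(OC(C)=O)cc1OC(C)=O | intermediate
19 | [4-acetoxy-2-hydroxy-3-(3-methylbut-2-en-1-yl)phenyl][(1R,2R,6S)-6-(2,4-diacetoxyphenyl)-2-{2,4-diacetoxy-5-[(3,5-diacetoxyphenyl)ethynyl]phenyl}-4-methylcyclohex-3-en-1-yl]methanone (not isolated) | CC(C)=CCc1c(OC(C)=O)ccc(C(=O)[C@@H]2[C@@H](c3ccc(OC(C)=O)cc3OC(C)=O)CC(C)=C[C@H]2c2cc(C#Cc3cc(OC(C)=O)cc(OC(C)=O)c3)c(OC(C)=O)cc2OC(C)=O)c1O | intermediate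
20 | [2,4-dihydroxy-3-(3-methylbut-2-en-1-yl)phenyl][(1R,2R,6S)-6-(2,4-dihydroxyphenyl)-2-{5-[(3,5-dihydroxyphenyl)ethynyl]-2,4-dihydroxyphenyl}-4-methylcyclohex-3-en-1-yl]methanone (not isolated) | CC(C)=CCc1c(O)ccc(C(=O)[C@@H]2[C@@H](c3ccc(O)cc3O)CC(C)=C[C@H]2c2cc(C#Cc3cc(O)cc(O)c3)c(O)cc2O)c1O | intermediate
21 | [2,4-dihydroxy-3-(3-methylbut-2-en-1-yl)phenyl][(1R,2R,6S)-6-(2,4-dihydroxyphenyl)-2-[2-(3,5-dihydroxyphenyl)-6-hydroxy-1-benzofuran-5-yl]-4-methylcyclohex-3-en-1-yl]methanone (CNP0150120.1) | CC(C)=CCc1c(O)ccc(C(=O)[C@@H]2[C@@H](c3ccc(O)cc3O)CC(C)=C[C@H]2c2cc3cc(-c4cc(O)cc(O)c4)oc3cc2O)c1O | target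

**Totals**
Total step count: 12.
Longest linear sequence: 5 steps (1 → 3 → 6 → 7 → 8 → 21, steps 1, 3, 4, 5, 12; the branch 9 → 10 → 11 → 15 → 18 → 21 is also 5).

**Three steps most likely to fail, with fallbacks**

Step 12 (one-flask Diels–Alder, deacetylation and furan closure). The risks are the exo/endo ratio, the sense and level of induction, and a slow closure of the electron-rich alkynyl phenoxide; the product can only be purified at the polyphenol stage (silica to remove VANOL, reversed-phase HPLC to remove the endo isomer). The fallback sets out from 18 and comes back at 21, and it builds the two rings in separate, isolable stages. Compound 18 is treated with K2CO3 and CuI (cat.) in degassed MeOH at 45 °C to give (E)-2-(3,5-dihydroxyphenyl)-5-(3-methylbuta-1,3-dien-1-yl)-1-benzofuran-6-ol F1. This is re-acetylated (Ac2O, Et3N, CH2Cl2) to (E)-5-[6-acetoxy-5-(3-methylbuta-1,3-dien-1-yl)-1-benzofuran-2-yl]-1,3-phenylene diacetate F2. F2 and 8 are then combined under the same (S)-VANOL/BH3·THF/AcOH borate conditions to give the exo cycloadduct hexaacetate F3, which is separated from the endo isomer on silica and assayed by chiral HPLC. K2CO3 in MeOH/THF at rt then removes the six acetates to give 21.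

Step 11 (Suzuki coupling). The risks are acetate loss under fluoride with early furan closure, and the sensitivity of the dienylboronate and diene. The fallback sets out from 15 and comes back at 18. A Heck reaction of 15 with 2-methylbut-3-en-2-ol (Pd(OAc)2, P(o-tol)3, Et3N, DMF, 90 °C) gives 4-[(3,5-diacetoxyphenyl)ethynyl]-6-[(E)-3-hydroxy-3-methylbut-1-en-1-yl]-1,3-phenylene diacetate F4. Neutral dehydration of this tertiary allylic alcohol with Burgess reagent (toluene, 60 °C) can only give the isopropenyl diene 18. This route needs neither 17 nor step 10.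

Step 1 (direct C-prenylation). The yield is typically low (about 30%) and the 5-prenyl and O-prenyl isomers must be removed. The fallback sets out from 1 and comes back at 7. Iodination of 1 (I2, HIO3, aq. EtOH) between the two oxygens gives 1-(2,4-dihydroxy-3-iodophenyl)ethan-1-one F5; two ortho-coupled aromatic doublets in the NMR confirm the 3-iodo isomer. Protection (MOMCl, NaH, DMF) gives 1-[3-iodo-2,4-bis(methoxymethoxy)phenyl]ethan-1-one F6. Stille coupling with tributyl(3-methylbut-2-en-1-yl)stannane (Pd(PPh3)4, DMF, 90 °C) gives 1-[2,4-bis(methoxymethoxy)-3-(3-methylbut-2-en-1-yl)phenyl]ethan-1-one F7. A standard KOH/EtOH Claisen–Schmidt condensation with 5 gives (E)-1-[2,4-bis(methoxymethoxy)-3-(3-methylbut-2-en-1-yl)phenyl]-3-[2,4-bis(methoxymethoxy)phenyl]prop-2-en-1-one F8. HCl/MeOH at 50 °C then gives 7.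

**Further compounds**
F1 | step 12 | (E)-2-(3,5-dihydroxyphenyl)-5-(3-methylbuta-1,3-dien-1-yl)-1-benzofuran-6-ol | C=C(C)/C=C/c1cc2cc(-c3cc(O)cc(O)c3)oc2cc1O
F2 | step 12 | (E)-5-[6-acetoxy-5-(3-methylbuta-1,3-dien-1-yl)-1-benzofuran-2-yl]-1,3-phenylene diacetate | C=C(C)/C=C/c1cc2cc(-c3cc(OC(C)=O)cc(OC(C)=O)c3)oc2cc1OC(C)=O
F3 | step 12 | [4-acetoxy-2-hydroxy-3-(3-methylbut-2-en-1-yl)phenyl][(1R,2R,6S)-6-(2,4-diacetoxyphenyl)-2-[6-acetoxy-2-(3,5-diacetoxyphenyl)-1-benzofuran-5-yl]-4-methylcyclohex-3-en-1-yl]methanone | CC(C)=CCc1c(OC(C)=O)ccc(C(=O)[C@@H]2[C@@H](c3ccc(OC(C)=O)cc3OC(C)=O)CC(C)=C[C@H]2c2cc3cc(-c4cc(OC(C)=O)cc(OC(C)=O)c4)oc3cc2OC(C)=O)c1O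
F4 | step 11 | 4-[(3,5-diacetoxyphenyl)ethynyl]-6-[(E)-3-hydroxy-3-methylbut-1-en-1-yl]-1,3-phenylene diacetate | CC(C)(O)/C=C/c1cc(C#Cc2cc(OC(C)=O)cc(OC(C)=O)c2)c(OC(C)=O)cc1OC(C)=O
F5 | step 1 | 1-(2,4-dihydroxy-3-iodophenyl)ethan-1-one | CC(=O)c1ccc(O)c(I)c1O
F6 | step 1 | 1-[3-iodo-2,4-bis(methoxymethoxy)phenyl]ethan-1-one | CC(=O)c1ccc(OCOC)c(I)c1OCOC
F7 | step 1 | 1-[2,4-bis(methoxymethoxy)-3-(3-methylbut-2-en-1-yl)phenyl]ethan-1-one | CC(=O)c1ccc(OCOC)c(CC=C(C)C)c1OCOC
F8 | step 1 | (E)-1-[2,4-bis(methoxymethoxy)-3-(3-methylbut-2-en-1-yl)phenyl]-3-[2,4-bis(methoxymethoxy)phenyl]prop-2-en-1-one | CC(C)=CCc1c(OCOC)ccc(C(=O)/C=C/c2ccc(OCOC)cc2OCOC)c1OCOC
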